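(All runs stem from a simulated flask on assumed constants, noise included.)

The grey run levels off after 8.00 min near 14.1% of the electrophile charged. The teal run, with 0.19 M of nucleophile against grey's 0.046 M, levels off at twice that.

in all of them: electrophile 0.18 M (fed, over 4.0 min)
- grey: nucleophile 0.046 M; free base 0.54 M; temperature −34 °C; run made earlier
- violet: nucleophile 0.11 M; free base 0.54 M; temperature −20 °C; run made earlier
- teal: nucleophile 0.19 M; free base 0.54 M; temperature −34 °C; run made earlier
- maple: nucleophile 0.0600 M; free base 0.540 M; at −40 °C throughout; time 40 min
- cedar: nucleophile 0.234 M; free base 0.540 M; at −40 °C until 4.0 min, from then on at −15 °C; time 40 min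

| run | time / min | target / % |
|---|---|---|
| grey | 2.50 | 11.8 |
| grey | 8.00 | 13.6 |
| grey | 12.0 | 13.9 |
| grey | 20.0 | 14.1 |
| grey | 30.0 | 13.7 |
| violet | 2.00 | 13.3 |
| violet | 4.00 | 17.9 |
| violet | 6.00 | 18.3 |
| violet | 10.0 | 18.0 |
| violet | 12.0 | 17.6 |
| teal | 2.50 | 16.7 |
| teal | 8.00 | 27.2 |
| teal | 12.0 | 27.2 |
| teal | 20.0 | 27.7 |
| teal | 30.0 | 28.2 |

(scatter of a reading: 0.3 percentage points)

- the flask that ends with the higher amount of target, in percent of the electrophile charged, or "neither" when 2 percentage points or less lies between them (maple / cedar / neither)
- final target, as a percentage of the electrophile charged, in maple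
- final target, as a percentage of the electrophile charged, in cedar

- what may be going on: electrophile + nucleophile -> acid set free + target; nucleophile + acid set free <-> protonated nucleophile; acid set free + free base <-> salt of the base; nucleophile + target -> over-reaction product; target <-> isomer of the product
- percentages count the whole charge, also what has not yet gone in

Two chemists argue over these runs, and both count with the catch: the target made per nucleophile charged, read at the level stretch of a run. One target takes one nucleophile, so the catch is a share of c(nucleophile). It reads 55.2% in grey, 29.5% in violet and 26.2% in teal, so it is lower in teal than in grey.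

The first chemist made the forecast: 17% in maple, 29% in cedar, cedar ahead. She expects the catch to go on falling with richer charges and holds that “warming with excess nucleophile costs some”. Her cedar figure means a catch of 22.3%.

The second chemist, whose reckoning this is and not the forecast's, sees violet at 29.5%, with less nucleophile than teal but also at another temperature. His guess is that the catch has stopped falling, so he keeps teal's catch for the rich flask, which gives cedar 34.1%. Grey's catch gives maple 18.4%. Both name cedar; they part on its catch.

    electrophile + nucleophile → acid set free + target (k = 0.151 M⁻¹ s⁻¹, Ea = 47.0 kJ mol⁻¹)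
    nucleophile + acid set free ⇌ protonated nucleophile, settled at all times (K = 500 M⁻¹, ΔH = 20.0 kJ mol⁻¹)
    acid set free + free base ⇌ salt of the base (K = 41.1 M⁻¹, k = 1.58 M⁻¹ s⁻¹, Ea = 39.0 kJ mol⁻¹, ΔH = 34.0 kJ mol⁻¹)
    nucleophile + target → over-reaction product (k = 0.0895 M⁻¹ s⁻¹, Ea = 47.0 kJ mol⁻¹)
    target ⇌ isomer of the product (K = 0.870, k = 0.00270 s⁻¹, Ea = 66.0 kJ mol⁻¹, ΔH = −63.0 kJ mol⁻¹)
    (constants at −40 °C)

The simulation gives 36.4% in cedar and 13.5% in maple, so cedar ends higher, as both said. The forecast is 7.4 percentage points low on cedar, and the second chemist is high on maple. At 40.0 min cedar has 0% of its nucleophile, the limiting reagent, left, and 46.1% of the electrophile stands as over-reaction product. Cedar's catch is 28.0%, above teal's 26.2%, so it did not fall on; maple's is 40.5%.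

A neighbour of maple takes 0.24 M of nucleophile and stays at −40 °C to the end. Teal's catch gives it 35.0% of target, but the computed flask gives 22.9%, a catch of 17.2%, with 19.9% as isomer of the product against cedar's 1.36%. In this cold, rich flask the catch is below teal's, which is the way the forecast's falling catch runs.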